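**Retrosynthetic overview**
1. Structural feature used: ring A has oxygen on C5, C7 and C8a (every second carbon), and C4a, between C5 and C8a, bears carbon C4. This is the pattern of an acylphloroglucinol made from a linear β-polycarbonyl chain. The fourth oxygen, the C8 methoxy between C7 and C8a, can come in on the α-carbon of the chain's ester end.
2. Lactone ring last: O1–C2 and C3=C4 are cut to a 2-hydroxy-3,4,6-trimethoxybenzophenone and a two-carbon phosphorus ylide. The free C8a–OH comes from the tetramethyl ether by chelation-directed ether cleavage, which also frees the ring B phenol.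
3. Ring A: the C4a–C8a bond is cut (retro-Claisen) to methyl 7-aryl-2-methoxy-3,5,7-trioxoheptanoate.
4. Chain: the C6–C7 bond (coumarin numbering) is cut to the bis(silyl enol ether) of the aroylacetone (from O-benzyl isoacetovanillone and ethyl acetate) and the half acid chloride of dimethyl methoxymalonate.
5. Order of rings: ring B is bought, ring A is closed in step 7, the lactone ring in step 10.

Key step: step 7

Assumption: the β-polycarbonyl compounds are drawn as keto forms although they are largely enolised, the methoxy-bearing carbon of 8 to 12 is racemic and labile and disappears on aromatisation (the target has no stereocentre), and the Z geometry drawn for 5, 6 and 10 has no bearing on the outcome.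

**Step 1**
Reactants: 1 3-hydroxy-4-methoxyacetophenone
Product: 2 3-benzyloxy-4-methoxyacetophenone
Conditions: BnBr, K2CO3, DMF, 60 °C
Reagents that add atoms: benzyl bromide BrCc1ccccc1
Why: Williamson ether synthesis on the only acidic OH masks the ring B phenol, which must stay distinguishable from the three ring A phenols that are methylated in step 8.

**Step 2**
Reactants: 2 3-benzyloxy-4-methoxyacetophenone, 3 ethyl acetate
Product: 4 1-(3-benzyloxy-4-methoxyphenyl)butane-1,3-dione
Conditions: NaH, THF, reflux; then 1 M HCl
Reagents that add atoms: none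
Why: Crossed Claisen condensation of the methyl ketone enolate with ethyl acetate is pulled to completion by irreversible deprotonation of the 1,3-diketone formed, the standard access to aroylacetones.

**Step 3**
Reactants: 4 1-(3-benzyloxy-4-methoxyphenyl)butane-1,3-dione
Product: 6 (1Z)-1-(3-benzyloxy-4-methoxyphenyl)-1,3-bis(trimethylsilyloxy)buta-1,3-diene, via monosilyl enol ether 5 (not isolated)
Conditions: TMSOTf (2.3 equiv), Et3N (2.6 equiv), Et2O, 0 °C to rt; used crude
Reagents that add atoms: trimethylsilyl trifluoromethanesulfonate C[Si](C)(C)OS(=O)(=O)C(F)(F)F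
Why: Soft enolisation with TMSOTf and Et3N silylates the enol of the 1,3-diketone to 5 and then enolises its remaining methyl ketone, the established double O-silylation that turns a 1,3-diketone into a 1,3-bis(silyloxy)diene, a neutral stand-in for the diketone dianion with its highest nucleophilicity at the terminal carbon.

**Step 4**
Reactants: 7 dimethyl methoxymalonate
Product: 8 2,3-dimethoxy-3-oxopropanoic acid (methyl hydrogen methoxymalonate, racemic)
Conditions: KOH (1.0 equiv), MeOH, 0 °C to rt; then 1 M HCl
Reagents that add atoms: potassium hydroxide [K+].[OH-]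
Why: Monosaponification of a malonic diester stops after one ester because the carboxylate formed shields the second ester from hydroxide.

**Step 5**
Reactants: 8 2,3-dimethoxy-3-oxopropanoic acid
Product: 9 methyl 3-chloro-2-methoxy-3-oxopropanoate (racemic)
Conditions: (COCl)2, cat. DMF, CH2Cl2, 0 °C to rt; used crude
Reagents that add atoms: oxalyl chloride ClC(=O)C(=O)Cl
Why: Acid chloride formation through the Vilsmeier-type chloroiminium species runs at room temperature, below the point at which a malonic half acid loses CO2.

**Step 6**
Reactants: 6 (1Z)-1-(3-benzyloxy-4-methoxyphenyl)-1,3-bis(trimethylsilyloxy)buta-1,3-diene, 9 methyl 3-chloro-2-methoxy-3-oxopropanoate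
Product: 11 methyl 7-(3-benzyloxy-4-methoxyphenyl)-2-methoxy-3,5,7-trioxoheptanoate, via silyl enol ether 10 (not isolated)
Conditions: CH2Cl2, −78 °C to rt; then 1 M HCl, THF, 0 °C
Reagents that add atoms: none
Why: Vinylogous Mukaiyama-type C-acylation of a 1,3-bis(silyl enol ether) by an acid chloride occurs at the terminal diene carbon, needs no base so that the acidic CH of 9 cannot divert the reaction to proton transfer or ketene formation, and spares the much less electrophilic methyl ester, after which mild acid removes the remaining silyl group of 10.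

**Step 7**
Reactants: 11 methyl 7-(3-benzyloxy-4-methoxyphenyl)-2-methoxy-3,5,7-trioxoheptanoate
Product: 13 (3-benzyloxy-4-methoxyphenyl)(2,4,6-trihydroxy-3-methoxyphenyl)methanone, via cyclohexanetrione tautomer 12 (not isolated)
Conditions: Mg(OMe)2 (5 equiv), MeOH, reflux, N2; then cold 1 M HCl
Reagents that add atoms: none
Why: Mg(OMe)2 turns 11 into a magnesium-chelated polyenolate whose bound oxygens bend the chain into a loop, the carbanion at chain C6 (between the C5 and C7 ketones) adds to the ester carbonyl C1, methoxide is expelled, and trione 12 enolises irreversibly to the arene. The closest known reaction is the intramolecular Claisen (Dieckmann-type) cyclisation of 3,5,7-triketo esters to acylphloroglucinols, the laboratory counterpart of polyketide folding. Ring A closes 6-exo-trig at the ester carbonyl (the enolate may be counted as enolexo through C7 or enolendo through C5, both allowed for a six-membered ring) and the one new bond is C4a–C8a; chain C1, C3 and C5 deliver the oxygens of C8a, C7 and C5, chain C2 delivers the C8 methoxy, and the C7 ketone is kept as the future C4. No stereocentre is formed and the labile one at chain C2 is erased on aromatisation. The step needs Claisen folding to win over aldol folding (chain C2 onto the C7 ketone), and the substrate secures this because the aldol adduct would carry a quaternary C2 that bars aromatisation and so stays reversible, because C2 is a hindered, oxygen-bearing and less readily formed carbanion, because the C7 ketone is deactivated by the para-methoxy ring, and because the inductive pull of the 2-methoxy group sharpens the ester as an acceptor. Lactonisation through the C5 enol oxygen is the remaining drain, and it should be held back by magnesium binding of the enolate oxygens and reversed by methanolysis, whereas the phenolate of 13 is a thermodynamic sink.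

**Step 8**
Reactants: 13 (3-benzyloxy-4-methoxyphenyl)(2,4,6-trihydroxy-3-methoxyphenyl)methanone
Product: 14 (3-benzyloxy-4-methoxyphenyl)(2,3,4,6-tetramethoxyphenyl)methanone
Conditions: Me2SO4 (excess), K2CO3, acetone, reflux
Reagents that add atoms: dimethyl sulfate COS(=O)(=O)OC
Why: Exhaustive Williamson O-methylation with an excess of a hard electrophile caps all three phenols, the two hydrogen-bonded ortho ones on prolonged reflux, and dimethyl sulfate with K2CO3 in acetone favours O- over C-alkylation of the phloroglucinol nucleus.

**Step 9**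
Reactants: 14 (3-benzyloxy-4-methoxyphenyl)(2,3,4,6-tetramethoxyphenyl)methanone
Product: 16 (3-hydroxy-4-methoxyphenyl)(2-hydroxy-3,4,6-trimethoxyphenyl)methanone, via bis(dichloroboryl) ether 15 (not isolated)
Conditions: BCl3 (4 equiv), C6HMe5 (3 equiv), CH2Cl2, −78 to 0 °C; then H2O
Reagents that add atoms: none
Why: In this chelation-directed Lewis acid ether cleavage, BCl3 bound to the ketone oxygen reaches only the two ortho methoxy groups and should take the one at C2, which is twisted out of the ring plane between the aroyl group and the C3 methoxy and is therefore the more basic and more strained, while the benzyl ether falls at the same time and its cation is trapped by pentamethylbenzene.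

**Step 10**
Reactants: 16 (3-hydroxy-4-methoxyphenyl)(2-hydroxy-3,4,6-trimethoxyphenyl)methanone, 17 ethyl (triphenylphosphoranylidene)acetate
Product: 19 4-(3-hydroxy-4-methoxyphenyl)-5,7,8-trimethoxy-2H-chromen-2-one (target), via Z-acrylate 18 (not isolated)
Conditions: 17 (3 equiv), xylene, reflux
Reagents that add atoms: none
Why: In the Wittig lactonisation known for 2-hydroxybenzophenones, the stabilised ylide olefinates the hydrogen-bond-activated ketone and acrylate 18, with its ester cis to the ortho phenol, closes the six-membered lactone with loss of ethanol, while the remote ring B phenol has no electrophile within reach.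

**Compound list**
1 | 3-hydroxy-4-methoxyacetophenone | CC(=O)c1ccc(OC)c(O)c1 | starting material
2 | 3-benzyloxy-4-methoxyacetophenone | CC(=O)c1ccc(OC)c(OCc2ccccc2)c1 | intermediate
3 | ethyl acetate | CCOC(C)=O | starting material
4 | 1-(3-benzyloxy-4-methoxyphenyl)butane-1,3-dione | CC(=O)CC(=O)c1ccc(OC)c(OCc2ccccc2)c1 | intermediate
5 | (3Z)-4-(3-benzyloxy-4-methoxyphenyl)-4-(trimethylsilyloxy)but-3-en-2-one | CC(=O)/C=C(\O[Si](C)(C)C)c1ccc(OC)c(OCc2ccccc2)c1 | intermediate
6 | (1Z)-1-(3-benzyloxy-4-methoxyphenyl)-1,3-bis(trimethylsilyloxy)buta-1,3-diene | C=C(O[Si](C)(C)C)/C=C(\O[Si](C)(C)C)c1ccc(OC)c(OCc2ccccc2)c1 | intermediate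
7 | dimethyl methoxymalonate | COC(C(=O)OC)C(=O)OC | starting material
8 | 2,3-dimethoxy-3-oxopropanoic acid (racemic) | COC(C(=O)O)C(=O)OC | intermediate
9 | methyl 3-chloro-2-methoxy-3-oxopropanoate (racemic) | COC(C(=O)Cl)C(=O)OC | intermediate
10 | methyl (6Z)-7-(3-benzyloxy-4-methoxyphenyl)-2-methoxy-3,5-dioxo-7-(trimethylsilyloxy)hept-6-enoate (racemic) | COC(=O)C(OC)C(=O)CC(=O)/C=C(\O[Si](C)(C)C)c1ccc(OC)c(OCc2ccccc2)c1 | intermediate
11 | methyl 7-(3-benzyloxy-4-methoxyphenyl)-2-methoxy-3,5,7-trioxoheptanoate (racemic at C2, keto form) | COC(=O)C(OC)C(=O)CC(=O)CC(=O)c1ccc(OC)c(OCc2ccccc2)c1 | intermediate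
12 | 2-(3-benzyloxy-4-methoxybenzoyl)-4-methoxycyclohexane-1,3,5-trione (keto tautomer of 13, labile centres) | COC1C(=O)CC(=O)C(C(=O)c2ccc(OC)c(OCc3ccccc3)c2)C1=O | intermediate
13 | (3-benzyloxy-4-methoxyphenyl)(2,4,6-trihydroxy-3-methoxyphenyl)methanone | COc1c(O)cc(O)c(C(=O)c2ccc(OC)c(OCc3ccccc3)c2)c1O | intermediate
14 | (3-benzyloxy-4-methoxyphenyl)(2,3,4,6-tetramethoxyphenyl)methanone | COc1cc(OC)c(C(=O)c2ccc(OC)c(OCc3ccccc3)c2)c(OC)c1OC | intermediate
15 | bis(dichloroboryl) ether of 16 | COc1ccc(C(=O)c2c(OC)cc(OC)c(OC)c2OB(Cl)Cl)cc1OB(Cl)Cl | intermediate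
16 | (3-hydroxy-4-methoxyphenyl)(2-hydroxy-3,4,6-trimethoxyphenyl)methanone | COc1ccc(C(=O)c2c(OC)cc(OC)c(OC)c2O)cc1O | intermediate
17 | ethyl (triphenylphosphoranylidene)acetate | CCOC(=O)C=P(c1ccccc1)(c1ccccc1)c1ccccc1 | starting material
18 | ethyl (2Z)-3-(3-hydroxy-4-methoxyphenyl)-3-(2-hydroxy-3,4,6-trimethoxyphenyl)prop-2-enoate | CCOC(=O)/C=C(\c1c(O)c(OC)c(OC)cc1OC)c1ccc(OC)c(O)c1 | intermediate
19 | 4-(3-hydroxy-4-methoxyphenyl)-5,7,8-trimethoxy-2H-chromen-2-one | COc1ccc(-c2cc(=O)oc3c(OC)c(OC)cc(OC)c23)cc1O | target

**Step count**
Total step count: 10.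
Longest linear sequence: 8 steps (1, 2, 3, 6, 7, 8, 9 and 10, from compound 1). Steps 4 and 5 form the side branch.

**Steps most likely to fail**

Step 7.
- Risk: the chain may fold or break in other ways. The C5 enol oxygen may be acylated instead of carbon C6, methoxide may cut the chain by retro-Claisen scission, or aldol closure followed by dehydration may occur.
- Fallback: ring A is bought rather than built, setting out from 2.
- Haloform oxidation of 2 (NaOCl, NaOH, dioxane–water, then HCl) should give 3-benzyloxy-4-methoxybenzoic acid F1.
- Trifluoroacetic anhydride in CH2Cl2 converts it into the mixed anhydride 3-benzyloxy-4-methoxybenzoyl trifluoroacetate F2.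
- F2 acylates commercial 1,2,3,5-tetramethoxybenzene in a Friedel–Crafts reaction. Its two free positions are equivalent, so only one ketone can form.
- The fallback comes back to the route at 14.

Step 6.
- Risk: the diene may be acylated on oxygen or at its central carbon, it may hydrolyse before it reacts, and the sensitive product may cyclise during work-up.
- Fallback: polyanion chemistry replaces the silyl enol ether, setting out from 4.
- LiN(iPr)2 (just over 3 equiv, THF) forms the dianion of 4, which is acylated at its terminal methyl carbon by methyl methoxyacetate. This gives 1-(3-benzyloxy-4-methoxyphenyl)-6-methoxyhexane-1,3,5-trione F3.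
- The trianion of F3 (LiN(iPr)2, THF) is carboxylated with CO2 at the most basic, methoxy-bearing terminal carbon. This gives 7-(3-benzyloxy-4-methoxyphenyl)-2-methoxy-3,5,7-trioxoheptanoic acid F4.
- Brief esterification with diazomethane in ether at 0 °C brings the fallback back to the route at 11.

Step 9.
- Risk: cleavage may take place at the other ortho methoxy group, it may run on to the methoxy next to the newly bound boron, or the benzyl cation may alkylate ring A.
- Fallback: the two ortho oxygens are told apart by partial alkylation instead of dealkylation, setting out from 13.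
- Me2SO4 (2 equiv), K2CO3 and acetone should methylate the unchelated para OH and the less hindered ortho OH. The OH wedged between ketone and methoxy stays free, giving (3-benzyloxy-4-methoxyphenyl)(2-hydroxy-3,4,6-trimethoxyphenyl)methanone F5.
- Ylide 17 in refluxing xylene passes through ethyl (2Z)-3-(3-benzyloxy-4-methoxyphenyl)-3-(2-hydroxy-3,4,6-trimethoxyphenyl)prop-2-enoate F6 to 4-(3-benzyloxy-4-methoxyphenyl)-5,7,8-trimethoxy-2H-chromen-2-one F7.
- Hydrogenolysis (H2, Pd/C, EtOAc, rt) brings the fallback back to the route at 19.

**Further compounds**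
F1 | step 7 | 3-benzyloxy-4-methoxybenzoic acid | COc1ccc(C(=O)O)cc1OCc1ccccc1
F2 | step 7 | 3-benzyloxy-4-methoxybenzoyl trifluoroacetate | COc1ccc(C(=O)OC(=O)C(F)(F)F)cc1OCc1ccccc1
F3 | step 6 | 1-(3-benzyloxy-4-methoxyphenyl)-6-methoxyhexane-1,3,5-trione | COCC(=O)CC(=O)CC(=O)c1ccc(OC)c(OCc2ccccc2)c1
F4 | step 6 | 7-(3-benzyloxy-4-methoxyphenyl)-2-methoxy-3,5,7-trioxoheptanoic acid (racemic) | COC(C(=O)O)C(=O)CC(=O)CC(=O)c1ccc(OC)c(OCc2ccccc2)c1
F5 | step 9 | (3-benzyloxy-4-methoxyphenyl)(2-hydroxy-3,4,6-trimethoxyphenyl)methanone | COc1cc(OC)c(C(=O)c2ccc(OC)c(OCc3ccccc3)c2)c(O)c1OC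
F6 | step 9 | ethyl (2Z)-3-(3-benzyloxy-4-methoxyphenyl)-3-(2-hydroxy-3,4,6-trimethoxyphenyl)prop-2-enoate | CCOC(=O)/C=C(\c1c(O)c(OC)c(OC)cc1OC)c1ccc(OC)c(OCc2ccccc2)c1
F7 | step 9 | 4-(3-benzyloxy-4-methoxyphenyl)-5,7,8-trimethoxy-2H-chromen-2-one | COc1ccc(-c2cc(=O)oc3c(OC)c(OC)cc(OC)c23)cc1OCc1ccccc1
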